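**The vessel.** A closed, stirred vessel at constant volume and constant temperature takes a charge of starting material, and every amount is read as percent of that charge.

| flask | starting material | remark | time |
|---|---|---|---|
| west | 0.15 M | run made earlier |  |
| north | 0.22 M | run made earlier |  |
| Thursday's | 0.30 M |  | 1.0 d |
| Tuesday's | 0.30 M |  | 2.0 d |

| run | time / h | ring / % | starting material / % |
|---|---|---|---|
| west | 3.00 | 3.9 | 36.8 |
| west | 5.00 | 6.2 | 28.8 |
| west | 8.00 | 7.9 | 26.8 |
| west | 10.0 | 9.7 | 25.5 |
| west | 15.0 | 12.2 | 24.8 |
| west | 25.0 | 18.1 | 23.6 |
| west | 40.0 | 27.8 | 20.3 |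
| north | 3.00 | 4.4 | 35.4 |
| north | 5.00 | 5.4 | 28.5 |
| north | 8.00 | 7.7 | 27.0 |
| north | 10.0 | 9.1 | 24.9 |
| north | 15.0 | 12.8 | 24.8 |
| north | 25.0 | 17.3 | 22.3 |
| north | 40.0 | 26.4 | 19.5 |

(scatter of a reading: 0.5 percentage points)

- a reading or a percentage of ring counts all its forms, free or not

- which of the two ends with the higher amount of ring, in percent of the starting material charged ("neither" if they lie within 2 percentage points) (Thursday's / Tuesday's / neither)
- ring at the end, in percent of the starting material charged, Thursday's
- ring at the end, in percent of the starting material charged, Tuesday's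

**First hours.** By 3.00 h the west run shows 36.8% starting material and 3.9% ring, which leaves 59.3% of its charge unread.

**Middle stretch.** From 10.0 h to 40.0 h the west run loses 5.2 percentage points of starting material, less than the 18 points gained as ring. The reckoning here takes the rise of ring as constant over this stretch, a pseudo-zero-order stretch. The north run, at 0.22 M, reaches 26.4% against the west run's 27.8%, so percentages are carried to 0.30 M as an assumption. The frozen gain, the rise of ring per hour over this stretch averaged across both runs, is 0.00590 h⁻¹ of the charge, or 14.2% per day.

**The end.** Starting from the mean ring of 9.40% at 10.0 h, the line gives 17.7% for Thursday's at 1.0 d. For Tuesday's at 2.0 d, which is 8.00 h past the last reading, it gives 31.8%. The gap of 14 points is wider than the margin of 2 points, so this reckoning puts Tuesday's higher.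

**The forecast.** The forecast names Tuesday's, with 17.5% and 32%, 0.20 points below and 0.20 points above the line. Its ground: “at a steady 0.6 %/h, with no sign yet of slowing”.

**The flask.** The flask gives Tuesday's, with 17.4% for Thursday's and 29.5% for Tuesday's.

    starting material → ring (k = 0.0250 h⁻¹)
    2 starting material ⇌ open dimer (K = 8.60 L mol⁻¹, k = 0.0494 L mol⁻¹ h⁻¹)
    starting material ⇌ dormant form (K = 2.31, k = 0.477 h⁻¹)
    crystals ⇌ ring, rate k4*(cs4 - [ring]) while solid is left; crystals form when [ring] > cs4 (solubility = 7.20 mM, k = 2.02 h⁻¹)

**Two clocks.** In Tuesday's, of the turnover up to 2.0 d, half of that into dormant form is done by 0.563 h, far sooner than the 0.806 d for that into ring, and at 2.0 d dormant form holds 43.9% against 18.2% starting material. The frozen gain of 14.2% per day stands against the 12 points of ring that Tuesday's adds on its second day, while its starting material goes from 22.3% to 18.2%.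

**Five days.** For Tuesday's charge read at 5.0 d, the frozen gain gives 74.3%. The flask gives 54.8%, with starting material at 10.7%.

The earlier runs and the new flask were generated by integration from invented constants; the scatter is artificial.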